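## Retrosynthetic overview

1. Core numbering: C1 = methyl-bearing bridgehead, C2 = CH with the oxygenated chain, C3 = quaternary carbon, C4 = CH–O bridgehead, C5–C6 = CH2CH2 bridge (C6 on C1), O7 = bridge oxygen. The target (29) ⇐ side-chain endgame (Shi epoxide → bromide with inversion → chloride with retention; Sharpless epoxide → Wharton transposition) ⇐ bicyclic keto alcohol 18.
2. 18 ⇐ C1–C6 and O7–C4 made in one operation: Lewis-acid formal (3+2) cycloaddition of the C1 methyl ketone of acyclic 15 onto its own cyclopropane C4–C5–C6. The cyclopropane is activated by a geminal diester at C6, excised afterwards (hydrogenolysis, double photodecarboxylation).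
3. Enabling feature: the oxolane ring O7–C1–C6–C5–C4 is a carbonyl (C1=O7) plus a three-carbon 1,3-zwitterion (C4–C5–C6). The other two ring atoms C2–C3 (C3 quaternary) are a two-atom tether, so the ketone oxygen reaches C4 through a five-membered transition state and carbocycle and oxygen bridge close together.
4. 15 ⇐ (S)-carvone as a sacrificial ring: C5 → C2 (isopropenyl → C1 acetyl), doubly alkylated C6 → quaternary C3, scission of the ring C1–C2 bond → C4 aldehyde (→ cyclopropane) plus the 3-oxobutyl chain on C2.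
5. Ring order: carvone ring (used, then cleaved) → cyclopropane (made, then opened) → carbocycle and oxygen bridge in the same step → two side-chain epoxides (made, then opened).

Key step: step 9

Remark: 2, 11 and the Shi ketone are taken as commercial; the core locants above are also used for the acyclic precursors, and exo means syn to O7.

## Route

Step 1
Reactants: 1 (S)-(+)-carvone; 2 benzyl 3-bromopropyl ether
Product: 4 (5S)-6-[3-(benzyloxy)propyl]-2-methyl-5-(prop-1-en-2-yl)cyclohex-2-en-1-one (C6 epimers), via lithium dienolate 3 (not isolated)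
Conditions: LiN(iPr)2, THF, −78 °C; then 2, DMPU, −78 °C → rt
Reagents that add atoms: none
Why: Kinetic deprotonation at C6 of the enone gives the cross-conjugated lithium dienolate, which is alkylated by the primary bromide (enolate SN2 alkylation); the new C6 centre forms as an epimer mixture that is erased by re-enolisation in step 2.

Step 2
Reactants: 4 (5S)-6-[3-(benzyloxy)propyl]-2-methyl-5-(prop-1-en-2-yl)cyclohex-2-en-1-one
Product: 6 (5R,6S)-6-[3-(benzyloxy)propyl]-2,6-dimethyl-5-(prop-1-en-2-yl)cyclohex-2-en-1-one (6-methyl trans to isopropenyl), via lithium enolate 5 (not isolated)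
Conditions: LiN(iPr)2, THF, −78 °C; then MeI, −78 → 0 °C
Reagents that add atoms: iodomethane, CI
Why: Second enolate alkylation, in which the tetrasubstituted lithium enolate is methylated on the face anti to the neighbouring isopropenyl group, so the quaternary centre (future C3) is set with methyl trans and the benzyloxypropyl chain cis to isopropenyl.

Step 3
Reactants: 6 (5R,6S)-6-[3-(benzyloxy)propyl]-2,6-dimethyl-5-(prop-1-en-2-yl)cyclohex-2-en-1-one
Product: 8 (5R,6S)-6-[3-(benzyloxy)propyl]-2-hydroxy-2,6-dimethyl-5-(prop-1-en-2-yl)cyclohexan-1-one (C2 epimers), via lithium enolate 7 (not isolated)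
Conditions: LiBH(s-Bu)3, THF, −78 °C; then 3-phenyl-2-(phenylsulfonyl)oxaziridine, −78 → 0 °C
Reagents that add atoms: 3-phenyl-2-(phenylsulfonyl)oxaziridine, O=S(=O)(c1ccccc1)N1OC1c1ccccc1
Why: Conjugate hydride addition of the hindered borohydride to the β-unsubstituted enone gives the enolate regiospecifically, and its electrophilic hydroxylation by the N-sulfonyloxaziridine (Davis oxidation) installs the tertiary α-hydroxyl, whose configuration is irrelevant because this carbon becomes a ketone in step 5.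

Step 4
Reactants: 8 (5R,6S)-6-[3-(benzyloxy)propyl]-2-hydroxy-2,6-dimethyl-5-(prop-1-en-2-yl)cyclohexan-1-one
Product: 9 (3S,4R)-3-[3-(benzyloxy)propyl]-1,3-dimethyl-4-(prop-1-en-2-yl)cyclohexane-1,2-diol (mixture at C1 and C2)
Conditions: LiAlH4, THF, 0 °C → rt
Reagents that add atoms: none
Why: Hydride reduction of the hindered ketone gives the 1,2-diol needed for glycol cleavage, and either carbinol epimer is acceptable because both carbinol carbons become carbonyl groups.

Step 5
Reactants: 9 (3S,4R)-3-[3-(benzyloxy)propyl]-1,3-dimethyl-4-(prop-1-en-2-yl)cyclohexane-1,2-diol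
Product: 10 (2S,3R)-2-[3-(benzyloxy)propyl]-2-methyl-6-oxo-3-(prop-1-en-2-yl)heptanal
Conditions: NaIO4, THF/H2O, 0 °C → rt
Reagents that add atoms: none
Why: Periodate glycol cleavage (Malaprade reaction) opens the carvone-derived ring, releasing the neopentylic aldehyde (future C4) and the methyl ketone of the C2 side chain, while neither stereocentre is α to an enolisable carbonyl and both stay untouched.

Step 6
Reactants: 10 (2S,3R)-2-[3-(benzyloxy)propyl]-2-methyl-6-oxo-3-(prop-1-en-2-yl)heptanal; 11 dibenzyl malonate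
Product: 12 dibenzyl 2-[2-(3-benzyloxypropyl)-2-methyl-6-oxo-3-(prop-1-en-2-yl)heptylidene]propanedioate (stereocentres as in 10)
Conditions: TiCl4, pyridine, THF, 0 °C → rt
Reagents that add atoms: none
Why: Knoevenagel condensation in its TiCl4/pyridine variant, which tolerates α-quaternary aldehydes and in which the aldehyde should condense much faster than the methyl ketone; no stereocentre is formed.

Step 7
Reactants: 12 dibenzyl 2-[2-(3-benzyloxypropyl)-2-methyl-6-oxo-3-(prop-1-en-2-yl)heptylidene]propanedioate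
Product: 13 dibenzyl (2R)-2-[1-(benzyloxy)-4-methyl-8-oxo-5-(prop-1-en-2-yl)nonan-4-yl]cyclopropane-1,1-dicarboxylate (chain stereocentres as in 10)
Conditions: Me3S(O)I, NaH, DMSO/THF, 0 °C → rt
Reagents that add atoms: trimethylsulfoxonium iodide, C[S+](C)(C)=O.[I-]
Why: Corey–Chaykovsky cyclopropanation (Michael-initiated ring closure) of the doubly activated alkene, which should outrun ylide addition to the methyl ketone; the C4 centre is set in the conjugate addition, which by allylic 1,3-strain (C3 methyl in the alkene plane, cis to an ester) should occur anti to the branched C2 substituent and give the epimer needed for inversion in step 9.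

Step 8
Reactants: 13 dibenzyl (2R)-2-[1-(benzyloxy)-4-methyl-8-oxo-5-(prop-1-en-2-yl)nonan-4-yl]cyclopropane-1,1-dicarboxylate
Product: 15 dibenzyl (2R)-2-[5-acetyl-1-(benzyloxy)-4-methyl-8-oxononan-4-yl]cyclopropane-1,1-dicarboxylate, via secondary ozonide 14 (not isolated)
Conditions: O3, CH2Cl2, −78 °C (Sudan Red 7B end point); then Me2S, −78 °C → rt
Reagents that add atoms: ozone, [O-][O+]=O
Why: Ozonolysis with reductive work-up converts the isopropenyl group, the only C=C bond present, into the C1 acetyl group, so the ketone α to C2 is unveiled only now and under neutral conditions that should not epimerise C2.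

Step 9
Reactants: 15 dibenzyl (2R)-2-[5-acetyl-1-(benzyloxy)-4-methyl-8-oxononan-4-yl]cyclopropane-1,1-dicarboxylate
Product: 16 dibenzyl 3-endo-[3-(benzyloxy)propyl]-1,3-exo-dimethyl-2-exo-(3-oxobutyl)-7-oxabicyclo[2.2.1]heptane-6,6-dicarboxylate (core configuration of 29)
Conditions: Sc(OTf)3 (20 mol %), 4 Å MS, ClCH2CH2Cl, rt → 60 °C
Reagents that add atoms: none
Why: Sc(OTf)3 chelates the geminal diester and polarises the C4–C6 cyclopropane bond; the C1 ketone oxygen attacks C4 from the backside and the malonate carbanion released at C6 adds to the resulting cyclic oxocarbenium carbon C1, so O7–C4 and C1–C6 form in one operation. The closest known reaction type is the Lewis-acid-catalysed intramolecular formal (3+2) cross-cycloaddition of cyclopropane-1,1-diesters with tethered ketones to oxa-bridged bicycles. The oxolane O7/C1/C2/C3/C4 closes by 5-exo-tet substitution, and the carbocycle C1–C6 (and with it the second oxolane O7/C1/C6/C5/C4) closes by 6-(enolexo)-exo-trig addition of C6 to C1, possible only on the face of the oxocarbenium ion that carries the C5–C6 arm. C4 is set by stereospecific inversion of the cyclopropane centre fixed in step 7, and C1 by the geometric constraint of the bridge (C5 and C6 must be cis on the first oxolane), which places the oxygen bridge syn to the C2 chain and the C3 methyl group. The step needs attack at C4 and not C5, and reaction of the acetyl oxygen and not the remote ketone or the benzyl ether oxygen; the five-membered transition state, the higher substitution at C4 and the Thorpe–Ingold effect of quaternary C3 should secure the first, and the eight-membered ring required of the side-chain ketone the second. C2 is exposed to epimerisation only while it is α to the acetyl group and is locked once C1 becomes an ether carbon.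

Step 10
Reactants: 16 dibenzyl 3-endo-[3-(benzyloxy)propyl]-1,3-exo-dimethyl-2-exo-(3-oxobutyl)-7-oxabicyclo[2.2.1]heptane-6,6-dicarboxylate
Product: 17 3-endo-(3-hydroxypropyl)-1,3-exo-dimethyl-2-exo-(3-oxobutyl)-7-oxabicyclo[2.2.1]heptane-6,6-dicarboxylic acid
Conditions: H2 (1 atm), 10% Pd/C, EtOAc/MeOH, rt
Reagents that add atoms: none
Why: Hydrogenolysis cleaves the two benzyl esters and the benzyl ether in one operation, and no stereocentre or other functional group is affected.

Step 11
Reactants: 17 3-endo-(3-hydroxypropyl)-1,3-exo-dimethyl-2-exo-(3-oxobutyl)-7-oxabicyclo[2.2.1]heptane-6,6-dicarboxylic acid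
Product: 18 4-[3-endo-(3-hydroxypropyl)-1,3-exo-dimethyl-7-oxabicyclo[2.2.1]heptan-2-exo-yl]butan-2-one
Conditions: 9-mesityl-10-phenylacridinium tetrafluoroborate (5 mol %), PhSSPh (10 mol %), iPr2NEt (20 mol %), CF3CH2OH, 450 nm LEDs, rt
Reagents that add atoms: none
Why: Photoredox hydrodecarboxylation (carboxylate oxidation by the excited acridinium, loss of CO2, hydrogen-atom transfer from the thiol formed from PhSSPh) removes both carboxyl groups of the dialkylmalonic acid in turn and converts the activating C6 centre into the CH2 group of the target.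

Step 12
Reactants: 18 4-[3-endo-(3-hydroxypropyl)-1,3-exo-dimethyl-7-oxabicyclo[2.2.1]heptan-2-exo-yl]butan-2-one
Product: 19 3-[1,3-exo-dimethyl-2-exo-(3-oxobutyl)-7-oxabicyclo[2.2.1]heptan-3-endo-yl]propanal
Conditions: Dess–Martin periodinane, CH2Cl2, rt
Reagents that add atoms: none
Why: Dess–Martin oxidation takes the primary alcohol to the aldehyde, while the ketone and the ether bridge are inert.

Step 13
Reactants: 19 3-[1,3-exo-dimethyl-2-exo-(3-oxobutyl)-7-oxabicyclo[2.2.1]heptan-3-endo-yl]propanal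
Product: 20 4-[1,3-exo-dimethyl-3-endo-(4-methylpent-3-enyl)-7-oxabicyclo[2.2.1]heptan-2-exo-yl]butan-2-one
Conditions: iPrPPh3I, n-BuLi, THF, 0 °C; then 19, −78 °C → rt
Reagents that add atoms: isopropyltriphenylphosphonium iodide, CC(C)[P+](c1ccccc1)(c1ccccc1)c1ccccc1.[I-]
Why: Wittig olefination with the non-stabilised isopropylidene ylide, which at −78 °C should react with the aldehyde much faster than with the methyl ketone, gives the trisubstituted alkene of the future bromochloride terminus.

Step 14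
Reactants: 20 4-[1,3-exo-dimethyl-3-endo-(4-methylpent-3-enyl)-7-oxabicyclo[2.2.1]heptan-2-exo-yl]butan-2-one
Product: 21 ethyl (2E)-5-[1,3-exo-dimethyl-3-endo-(4-methylpent-3-enyl)-7-oxabicyclo[2.2.1]heptan-2-exo-yl]-3-methylpent-2-enoate
Conditions: (EtO)2P(O)CH2CO2Et, NaH, THF, 0 → 60 °C
Reagents that add atoms: triethyl phosphonoacetate, CCOC(=O)CP(=O)(OCC)OCC
Why: Horner–Wadsworth–Emmons olefination of the methyl ketone should give mainly the (E)-enoate (ester trans to the larger alkyl chain), the minor Z isomer being removed by chromatography.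

Step 15
Reactants: 21 ethyl (2E)-5-[1,3-exo-dimethyl-3-endo-(4-methylpent-3-enyl)-7-oxabicyclo[2.2.1]heptan-2-exo-yl]-3-methylpent-2-enoate
Product: 22 ethyl (2E)-5-{3-endo-[2-((2R)-3,3-dimethyloxiran-2-yl)ethyl]-1,3-exo-dimethyl-7-oxabicyclo[2.2.1]heptan-2-exo-yl}-3-methylpent-2-enoate
Conditions: 1,2:4,5-di-O-isopropylidene-β-D-erythro-2,3-hexodiulo-2,6-pyranose (Shi ketone, 30 mol %), KHSO5, K2CO3, Bu4NHSO4 (cat.), MeCN/CH2(OMe)2/aq. Na2B4O7, 0 °C
Reagents that add atoms: potassium peroxymonosulfate, [K+].[O-]S(=O)(=O)OO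
Why: Shi asymmetric epoxidation, in which the chiral dioxirane epoxidises the electron-rich trisubstituted alkene through a spiro transition state (the enoate is inert), and the D-fructose-derived ketone should deliver the (R)-epoxide under reagent control.

Step 16
Reactants: 22 ethyl (2E)-5-{3-endo-[2-((2R)-3,3-dimethyloxiran-2-yl)ethyl]-1,3-exo-dimethyl-7-oxabicyclo[2.2.1]heptan-2-exo-yl}-3-methylpent-2-enoate
Product: 23 ethyl (2E)-5-{3-endo-[(3S)-3-bromo-4-hydroxy-4-methylpentyl]-1,3-exo-dimethyl-7-oxabicyclo[2.2.1]heptan-2-exo-yl}-3-methylpent-2-enoate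
Conditions: Li2NiBr4, THF, 0 °C → rt
Reagents that add atoms: dilithium tetrabromonickelate, [Li+].[Li+].[Ni+2].[Br-].[Br-].[Br-].[Br-]
Why: SN2 opening of the trisubstituted epoxide by soft bromide at the less hindered secondary carbon, with inversion, should give the (S)-bromide and leave the tertiary C–O bond intact.

Step 17
Reactants: 23 ethyl (2E)-5-{3-endo-[(3S)-3-bromo-4-hydroxy-4-methylpentyl]-1,3-exo-dimethyl-7-oxabicyclo[2.2.1]heptan-2-exo-yl}-3-methylpent-2-enoate
Product: 24 ethyl (2E)-5-{3-endo-[(3S)-3-bromo-4-chloro-4-methylpentyl]-1,3-exo-dimethyl-7-oxabicyclo[2.2.1]heptan-2-exo-yl}-3-methylpent-2-enoate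
Conditions: HCl (4 M in 1,4-dioxane), CH2Cl2, −20 → 0 °C
Reagents that add atoms: hydrogen chloride, Cl
Why: SN1 chlorination of the tertiary alcohol with neighbouring-group participation of bromine (bridged bromonium ion opened by chloride at the tertiary carbon), so the (S)-CHBr centre is retained; the enoate tolerates HCl.

Step 18
Reactants: 24 ethyl (2E)-5-{3-endo-[(3S)-3-bromo-4-chloro-4-methylpentyl]-1,3-exo-dimethyl-7-oxabicyclo[2.2.1]heptan-2-exo-yl}-3-methylpent-2-enoate
Product: 25 (2E)-5-{3-endo-[(3S)-3-bromo-4-chloro-4-methylpentyl]-1,3-exo-dimethyl-7-oxabicyclo[2.2.1]heptan-2-exo-yl}-3-methylpent-2-en-1-ol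
Conditions: iBu2AlH, CH2Cl2, −78 °C
Reagents that add atoms: none
Why: DIBAL reduction of the α,β-unsaturated ester gives the (E)-allylic alcohol at −78 °C, where the alkyl bromide and chloride are inert.

Step 19
Reactants: 25 (2E)-5-{3-endo-[(3S)-3-bromo-4-chloro-4-methylpentyl]-1,3-exo-dimethyl-7-oxabicyclo[2.2.1]heptan-2-exo-yl}-3-methylpent-2-en-1-ol
Product: 26 [(2S,3S)-3-(2-{3-endo-[(3S)-3-bromo-4-chloro-4-methylpentyl]-1,3-exo-dimethyl-7-oxabicyclo[2.2.1]heptan-2-exo-yl}ethyl)-3-methyloxiran-2-yl]methanol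
Conditions: Ti(OiPr)4 (10 mol %), L-(+)-diethyl tartrate (12 mol %), t-BuOOH, 4 Å MS, CH2Cl2, −20 °C
Reagents that add atoms: tert-butyl hydroperoxide, CC(C)(C)OO
Why: Sharpless asymmetric epoxidation of the (E)-allylic alcohol with L-(+)-diethyl tartrate should give the (2S,3S)-epoxy alcohol, which fixes the future carbinol carbon under reagent control while the isolated halides are untouched.

Step 20
Reactants: 26 [(2S,3S)-3-(2-{3-endo-[(3S)-3-bromo-4-chloro-4-methylpentyl]-1,3-exo-dimethyl-7-oxabicyclo[2.2.1]heptan-2-exo-yl}ethyl)-3-methyloxiran-2-yl]methanol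
Product: 27 α,β-epoxy aldehyde of 26 (oxirane-2-carbaldehyde, both epoxide centres unchanged)
Conditions: Dess–Martin periodinane, CH2Cl2, 0 °C
Reagents that add atoms: none
Why: Dess–Martin oxidation converts the epoxy alcohol into the α,β-epoxy aldehyde under neutral conditions that leave the epoxide and the halides alone.

Step 21
Reactants: 27 α,β-epoxy aldehyde of 26
Product: 29 (3S)-5-[(1R,2S,3S,4S)-3-[(3S)-3-bromo-4-chloro-4-methylpentyl]-1,3-dimethyl-7-oxabicyclo[2.2.1]heptan-2-yl]-3-methylpent-1-en-3-ol, via epoxy hydrazone 28 (not isolated)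
Conditions: N2H4·H2O, AcOH (cat.), MeOH, 0 °C → rt
Reagents that add atoms: none
Why: Wharton transposition, in which the hydrazone opens the epoxide to a vinyl diazene that loses N2, gives the terminal vinyl group and the tertiary allylic alcohol with the C–O stereocentre from step 19 untouched.

## Compound list

1 | (S)-(+)-carvone, (5S)-2-methyl-5-(prop-1-en-2-yl)cyclohex-2-en-1-one | CC1=CC[C@@H](CC1=O)C(C)=C | starting material
2 | benzyl 3-bromopropyl ether | BrCCCOCc1ccccc1 | starting material
3 | lithium dienolate of 1 (C6 deprotonated; not isolated) | [Li+].CC1=CC[C@H](C(C)=C)C=C1[O-] | intermediate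
4 | (5S)-6-[3-(benzyloxy)propyl]-2-methyl-5-(prop-1-en-2-yl)cyclohex-2-en-1-one, C6 epimers | CC1=CC[C@@H](C(CCCOCc2ccccc2)C1=O)C(C)=C | intermediate
5 | lithium enolate of 4 (not isolated) | [Li+].CC1=CC[C@H](C(C)=C)C(CCCOCc2ccccc2)=C1[O-] | intermediate
6 | (5R,6S)-6-[3-(benzyloxy)propyl]-2,6-dimethyl-5-(prop-1-en-2-yl)cyclohex-2-en-1-one | CC1=CC[C@H](C(C)=C)[C@](C)(CCCOCc2ccccc2)C1=O | intermediate
7 | lithium enolate from conjugate reduction of 6 (not isolated) | [Li+].CC1=C([O-])[C@@](C)(CCCOCc2ccccc2)[C@@H](C(C)=C)CC1 | intermediate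
8 | (5R,6S)-6-[3-(benzyloxy)propyl]-2-hydroxy-2,6-dimethyl-5-(prop-1-en-2-yl)cyclohexan-1-one, C2 epimers | CC1(O)CC[C@H](C(C)=C)[C@](C)(CCCOCc2ccccc2)C1=O | intermediate
9 | (3S,4R)-3-[3-(benzyloxy)propyl]-1,3-dimethyl-4-(prop-1-en-2-yl)cyclohexane-1,2-diol, mixture at C1 and C2 | CC1(O)CC[C@H](C(C)=C)[C@](C)(CCCOCc2ccccc2)C1O | intermediate
10 | (2S,3R)-2-[3-(benzyloxy)propyl]-2-methyl-6-oxo-3-(prop-1-en-2-yl)heptanal | CC(=O)CC[C@H](C(C)=C)[C@](C)(CCCOCc1ccccc1)C=O | intermediate
11 | dibenzyl malonate | O=C(CC(=O)OCc1ccccc1)OCc1ccccc1 | starting material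
12 | dibenzyl 2-[2-(3-benzyloxypropyl)-2-methyl-6-oxo-3-(prop-1-en-2-yl)heptylidene]propanedioate, stereocentres as in 10 | CC(=O)CC[C@H](C(C)=C)[C@](C)(CCCOCc1ccccc1)C=C(C(=O)OCc2ccccc2)C(=O)OCc3ccccc3 | intermediate
13 | dibenzyl (2R)-2-[1-(benzyloxy)-4-methyl-8-oxo-5-(prop-1-en-2-yl)nonan-4-yl]cyclopropane-1,1-dicarboxylate | CC(=O)CC[C@H](C(C)=C)[C@](C)(CCCOCc1ccccc1)[C@H]2CC2(C(=O)OCc3ccccc3)C(=O)OCc4ccccc4 | intermediate
14 | secondary ozonide of 13 (3-methyl-1,2,4-trioxolan-3-yl in place of isopropenyl; not isolated) | CC(=O)CC[C@H](C1(C)OCOO1)[C@](C)(CCCOCc2ccccc2)[C@H]3CC3(C(=O)OCc4ccccc4)C(=O)OCc5ccccc5 | intermediate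
15 | dibenzyl (2R)-2-[5-acetyl-1-(benzyloxy)-4-methyl-8-oxononan-4-yl]cyclopropane-1,1-dicarboxylate | CC(=O)CC[C@H](C(C)=O)[C@](C)(CCCOCc1ccccc1)[C@H]2CC2(C(=O)OCc3ccccc3)C(=O)OCc4ccccc4 | intermediate
16 | dibenzyl 3-endo-[3-(benzyloxy)propyl]-1,3-exo-dimethyl-2-exo-(3-oxobutyl)-7-oxabicyclo[2.2.1]heptane-6,6-dicarboxylate | CC(=O)CC[C@H]1[C@](C)(CCCOCc3ccccc3)[C@@H]2CC(C(=O)OCc4ccccc4)(C(=O)OCc5ccccc5)[C@@]1(C)O2 | intermediate
17 | 3-endo-(3-hydroxypropyl)-1,3-exo-dimethyl-2-exo-(3-oxobutyl)-7-oxabicyclo[2.2.1]heptane-6,6-dicarboxylic acid | CC(=O)CC[C@H]1[C@](C)(CCCO)[C@@H]2CC(C(=O)O)(C(=O)O)[C@@]1(C)O2 | intermediate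
18 | 4-[3-endo-(3-hydroxypropyl)-1,3-exo-dimethyl-7-oxabicyclo[2.2.1]heptan-2-exo-yl]butan-2-one | CC(=O)CC[C@H]1[C@](C)(CCCO)[C@@H]2CC[C@@]1(C)O2 | intermediate
19 | 3-[1,3-exo-dimethyl-2-exo-(3-oxobutyl)-7-oxabicyclo[2.2.1]heptan-3-endo-yl]propanal | CC(=O)CC[C@H]1[C@](C)(CCC=O)[C@@H]2CC[C@@]1(C)O2 | intermediate
20 | 4-[1,3-exo-dimethyl-3-endo-(4-methylpent-3-enyl)-7-oxabicyclo[2.2.1]heptan-2-exo-yl]butan-2-one | CC(=O)CC[C@H]1[C@](C)(CCC=C(C)C)[C@@H]2CC[C@@]1(C)O2 | intermediate
21 | ethyl (2E)-5-[1,3-exo-dimethyl-3-endo-(4-methylpent-3-enyl)-7-oxabicyclo[2.2.1]heptan-2-exo-yl]-3-methylpent-2-enoate | CCOC(=O)/C=C(\C)CC[C@H]1[C@](C)(CCC=C(C)C)[C@@H]2CC[C@@]1(C)O2 | intermediate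
22 | (R)-epoxide of 21 at the 4-methylpent-3-enyl terminus | CCOC(=O)/C=C(\C)CC[C@H]1[C@](C)(CC[C@H]3OC3(C)C)[C@@H]2CC[C@@]1(C)O2 | intermediate
23 | (3S)-3-bromo-4-hydroxy-4-methylpentyl enoate | CCOC(=O)/C=C(\C)CC[C@H]1[C@](C)(CC[C@H](Br)C(C)(C)O)[C@@H]2CC[C@@]1(C)O2 | intermediate
24 | (3S)-3-bromo-4-chloro-4-methylpentyl enoate | CCOC(=O)/C=C(\C)CC[C@H]1[C@](C)(CC[C@H](Br)C(C)(C)Cl)[C@@H]2CC[C@@]1(C)O2 | intermediate
25 | (2E)-allylic alcohol from 24 | OC/C=C(\C)CC[C@H]1[C@](C)(CC[C@H](Br)C(C)(C)Cl)[C@@H]2CC[C@@]1(C)O2 | intermediate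
26 | (2S,3S)-2,3-epoxy alcohol from 25 | OC[C@@H]1O[C@@]1(C)CC[C@H]2[C@](C)(CC[C@H](Br)C(C)(C)Cl)[C@@H]3CC[C@@]2(C)O3 | intermediate
27 | α,β-epoxy aldehyde from 26 | O=C[C@@H]1O[C@@]1(C)CC[C@H]2[C@](C)(CC[C@H](Br)C(C)(C)Cl)[C@@H]3CC[C@@]2(C)O3 | intermediate
28 | hydrazone of 27 (not isolated) | NN=C[C@@H]1O[C@@]1(C)CC[C@H]2[C@](C)(CC[C@H](Br)C(C)(C)Cl)[C@@H]3CC[C@@]2(C)O3 | intermediate
29 | (3S)-5-[(1R,2S,3S,4S)-3-[(3S)-3-bromo-4-chloro-4-methylpentyl]-1,3-dimethyl-7-oxabicyclo[2.2.1]heptan-2-yl]-3-methylpent-1-en-3-ol | C=C[C@@](C)(O)CC[C@H]1[C@](C)(CC[C@H](Br)C(C)(C)Cl)[C@@H]2CC[C@@]1(C)O2 | target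

## Step count and risks

Total step count: 21. Longest linear sequence: 21 steps from (S)-carvone (1); 2 and 11 are used as purchased.

Steps most likely to fail:

Step 9. The donor carbon of the cyclopropane carries only alkyl groups, so ring opening may be slow, the oxygen may attack C5 instead of C4, the benzyl ether oxygen may intervene, or the 1,5-diketone may undergo acid-induced aldol condensation first. The fallback sets out from 10 and returns at 17; it replaces Lewis-acid activation of a malonate by a spiro-activated acceptor that opens under nearly neutral conditions. Aldehyde 10 is condensed with Meldrum's acid (piperidinium acetate, CH2Cl2) to the alkylidene Meldrum's acid F1. Me3S(O)I/NaH converts it into the spirocyclopropane F2, and ozonolysis gives the acetyl spirocyclopropane F3. Heating in toluene (or Yb(OTf)3 in catalytic amount) should give the spiro cycloadduct F4. Aqueous HCl in THF at rt hydrolyses the isopropylidene malonate to the malonic acid benzyl ether F5, and hydrogenolysis (H2, Pd/C) gives 17.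

Step 7. The ylide addition next to the quaternary centre may show low or reversed facial selectivity, which would put the oxygen bridge on the wrong face in step 9. The fallback sets out from 12 and returns at 16; it uses the C4 epimer productively by changing the annulation from single to double inversion. The epimeric cyclopropane F6, separated from 13 by chromatography, is ozonised to the epimeric diketone F7. MgI2 in THF should open it by iodide attack at C4 (first inversion); the γ-iodo malonate adds to the C1 ketone to give the iodo aldolate F8 (not isolated), whose alkoxide displaces iodide at C4 (second inversion) to give 16.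

Step 16. Bromide may add at the tertiary epoxide carbon, or the epoxide may ionise and rearrange; in step 17 elimination from the bromonium ion may compete; each erodes the CHBr centre. The fallback sets out from 21 and returns at 24, replacing steps 15–17. Anti bromochlorination of the trisubstituted alkene with BrCl made in situ (N-bromosuccinimide, Bu4NCl, CH2Cl2, −78 °C; chloride at the tertiary carbon) gives 24 together with its C–Br epimer F9, which is removed by preparative HPLC.

## Further compounds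

F1 | step 9 | 5-[2-(3-benzyloxypropyl)-2-methyl-6-oxo-3-(prop-1-en-2-yl)heptylidene]-2,2-dimethyl-1,3-dioxane-4,6-dione (stereocentres as in 10) | CC(=O)CC[C@H](C(C)=C)[C@](C)(CCCOCc1ccccc1)C=C2C(=O)OC(C)(C)OC2=O
F2 | step 9 | 1-substituted 6,6-dimethyl-5,7-dioxaspiro[2.5]octane-4,8-dione (spirocyclopropane from F1) | CC(=O)CC[C@H](C(C)=C)[C@](C)(CCCOCc1ccccc1)[C@H]2CC23C(=O)OC(C)(C)OC3=O
F3 | step 9 | acetyl spirocyclopropane (isopropenyl of F2 replaced by acetyl) | CC(=O)CC[C@H](C(C)=O)[C@](C)(CCCOCc1ccccc1)[C@H]2CC23C(=O)OC(C)(C)OC3=O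
F4 | step 9 | spiro cycloadduct (7-oxabicyclo[2.2.1]heptane with C6 spiro-linked to the isopropylidene malonate) | CC(=O)CC[C@H]1[C@](C)(CCCOCc3ccccc3)[C@@H]2CC4(C(=O)OC(C)(C)OC4=O)[C@@]1(C)O2
F5 | step 9 | O-benzyl ether of 17 (malonic acid) | CC(=O)CC[C@H]1[C@](C)(CCCOCc3ccccc3)[C@@H]2CC(C(=O)O)(C(=O)O)[C@@]1(C)O2
F6 | step 7 | C4 epimer of 13, (2S)-cyclopropane | CC(=O)CC[C@H](C(C)=C)[C@](C)(CCCOCc1ccccc1)[C@@H]2CC2(C(=O)OCc3ccccc3)C(=O)OCc4ccccc4
F7 | step 7 | C4 epimer of 15, (2S)-cyclopropane | CC(=O)CC[C@H](C(C)=O)[C@](C)(CCCOCc1ccccc1)[C@@H]2CC2(C(=O)OCc3ccccc3)C(=O)OCc4ccccc4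
F8 | step 7 | iodo aldol intermediate, dibenzyl 2-hydroxy-5-iodo-2,4-dimethylcyclohexane-1,1-dicarboxylate bearing the C2 and C3 chains (written as the alcohol) | CC(=O)CC[C@H]1[C@](C)(CCCOCc2ccccc2)[C@H](I)CC(C(=O)OCc3ccccc3)(C(=O)OCc4ccccc4)[C@@]1(C)O
F9 | step 16 | C–Br epimer of 24, (3R)-3-bromo-4-chloro-4-methylpentyl | CCOC(=O)/C=C(\C)CC[C@H]1[C@](C)(CC[C@@H](Br)C(C)(C)Cl)[C@@H]2CC[C@@]1(C)O2
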